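**Strategy.** The flavonol is cut through ring C: the C4 carbonyl carbon sits between C4a of ring A and C3, O1 hangs on C8a next to C4a, and C2 carries ring B. C4 can therefore come from carbon monoxide, C2–C3 from an arylacetylene, and O1/C8a/C4a from an o-iodophenol. One palladium-catalysed carbonylative annulation joins a fully oxygenated ring-A iodophenol (free OH flanked by OMe and I, two benzyl ethers) with the benzyl-protected ring-B arylacetylene and CO, forming C4a–C4, C4–C3 and O1–C2 and closing the pyranone. C3 hydroxylation and hydrogenolysis finish the synthesis.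

Key step: step 10

Assumption: the target has no stereogenic element, so the "single enantiomer" is the achiral compound itself and no stereocontrol is needed.

**Route**

Step 1
Reactants: 1 2,4,6-trihydroxybenzaldehyde; 2 benzyl bromide
Product: 3 2,4-bis(benzyloxy)-6-hydroxybenzaldehyde
Conditions: BnBr (2.05 equiv), K2CO3 (2.1 equiv), DMF, 0 °C → rt
Reagents that add atoms: benzyl bromide (2), BrCc1ccccc1
Why: Williamson etherification should stop at the 2,4-dibenzyl ether because the para hydroxyl and one ortho hydroxyl are alkylated readily, whereas the last ortho hydroxyl is held in a strong hydrogen bond to the formyl oxygen and is far less nucleophilic under carbonate conditions.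

Step 2
Reactants: 3 2,4-bis(benzyloxy)-6-hydroxybenzaldehyde
Product: 4 2,4-bis(benzyloxy)-6-(methoxymethoxy)benzaldehyde
Conditions: NaH, MOMCl, DMF, 0 °C → rt
Reagents that add atoms: chloromethyl methyl ether, COCCl
Why: Full deprotonation with NaH breaks the chelate and the phenoxide is O-alkylated by MOMCl (Williamson-type acetal formation), giving an ether that survives the next two steps and later directs metalation.

Step 3
Reactants: 4 2,4-bis(benzyloxy)-6-(methoxymethoxy)benzaldehyde
Product: 6 2,4-bis(benzyloxy)-6-(methoxymethoxy)phenol, via aryl formate 5 (not isolated)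
Conditions: mCPBA, CH2Cl2, 0 °C → rt; then K2CO3 (cat.), MeOH, rt
Reagents that add atoms: 3-chloroperbenzoic acid, O=C(OO)c1cccc(Cl)c1
Why: A peracid Baeyer–Villiger (Dakin-type) oxidation is chosen because the fully etherified aldehyde has no free ortho or para hydroxyl for an alkaline-peroxide Dakin reaction; the 2,4,6-trialkoxyaryl group should migrate in preference to hydrogen, and brief methanolysis cleaves the aryl formate to the phenol.

Step 4
Reactants: 6 2,4-bis(benzyloxy)-6-(methoxymethoxy)phenol
Product: 7 1,5-bis(benzyloxy)-2-methoxy-3-(methoxymethoxy)benzene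
Conditions: MeI, K2CO3, DMF, rt
Reagents that add atoms: iodomethane, CI
Why: Williamson methylation of the hindered but acidic phenol should proceed cleanly and caps the air-sensitive electron-rich phenol as the future C8 methoxy group.

Step 5
Reactants: 7 1,5-bis(benzyloxy)-2-methoxy-3-(methoxymethoxy)benzene
Product: 9 1,5-bis(benzyloxy)-2-iodo-4-methoxy-3-(methoxymethoxy)benzene, via aryllithium 8 (not isolated)
Conditions: n-BuLi, THF, −78 → 0 °C; then I2, THF, −78 °C → rt
Reagents that add atoms: iodine, II; n-butyllithium, [Li]CCCC (its lithium is held only in intermediate 8)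
Why: Directed ortho-metalation: the chelating MOM ether has a single ortho C–H, further acidified by the flanking benzyloxy group, so n-BuLi at low temperature should lithiate there and not between the two benzyloxy groups, and iodine then traps the aryllithium.

Step 6
Reactants: 9 1,5-bis(benzyloxy)-2-iodo-4-methoxy-3-(methoxymethoxy)benzene
Product: 10 3,5-bis(benzyloxy)-2-iodo-6-methoxyphenol
Conditions: HCl (cat.), MeOH–THF, 40 °C
Reagents that add atoms: none
Why: Acid-catalysed acetal exchange with methanol should remove the MOM ether while benzyl ethers, the methyl ether and the aryl iodide are left untouched, the acid being kept dilute to avoid protodeiodination of the electron-rich ring.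

Step 7
Reactants: 11 methyl 3,5-dihydroxy-4-methoxybenzoate; 2 benzyl bromide
Product: 12 methyl 3,5-bis(benzyloxy)-4-methoxybenzoate
Conditions: BnBr (2.3 equiv), K2CO3, DMF, 60 °C
Reagents that add atoms: benzyl bromide (2), BrCc1ccccc1
Why: Williamson etherification of the two equivalent phenols should go to completion, the methyl ester being inert to carbonate in DMF.

Step 8
Reactants: 12 methyl 3,5-bis(benzyloxy)-4-methoxybenzoate
Product: 13 [3,5-bis(benzyloxy)-4-methoxyphenyl]methanol
Conditions: LiAlH4, THF, 0 °C
Reagents that add atoms: none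
Why: Hydride reduction of the ester with LiAlH4 should give the benzylic alcohol without touching the aryl benzyl or methyl ethers.

Step 9
Reactants: 13 [3,5-bis(benzyloxy)-4-methoxyphenyl]methanol
Product: 15 1,3-bis(benzyloxy)-5-ethynyl-2-methoxybenzene, via aldehyde 14 (not isolated)
Conditions: activated MnO2, THF, rt; then dimethyl (1-diazo-2-oxopropyl)phosphonate, K2CO3, MeOH, rt
Reagents that add atoms: dimethyl (1-diazo-2-oxopropyl)phosphonate (Ohira–Bestmann reagent), CC(=O)C(=[N+]=[N-])P(=O)(OC)OC
Why: Activated MnO2 oxidises the benzylic alcohol selectively to the aldehyde, and the Ohira–Bestmann variant of the Seyferth–Gilbert homologation, run in the same flask under mild carbonate/methanol conditions, should convert the electron-rich aldehyde into the terminal alkyne through a vinylidene carbene 1,2-shift.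

Step 10
Reactants: 10 3,5-bis(benzyloxy)-2-iodo-6-methoxyphenol; 15 1,3-bis(benzyloxy)-5-ethynyl-2-methoxybenzene; 16 carbon monoxide
Product: 19 5,7-bis(benzyloxy)-2-[3,5-bis(benzyloxy)-4-methoxyphenyl]-8-methoxychromen-4-one, via ynone 17 (not isolated), via enaminone 18 (not isolated)
Conditions: PdCl2(dppf) (5 mol %), CO (20 bar), Et2NH–toluene (1:1), 110 °C, autoclave
Reagents that add atoms: carbon monoxide (16), [C-]#[O+]; diethylamine, CCNCC (held only in intermediate 18 and released on ring closure)
Why: Pd(0) inserts into the C–I bond of 10, CO insertion gives the aroyl–palladium species, and copper-free Sonogashira-type alkynylation with 15 releases the o-hydroxyaryl ynone 17 (C4a–C4 and C4–C3 formed). Diethylamine then adds in conjugate fashion to give enaminone 18, and the C8a hydroxyl attacks C2 and expels the amine, so ring C closes by a 6-endo-trig addition–elimination (O1–C2) instead of the 5-exo-dig attack at C3 that leads to aurones. The closest known reaction type is the palladium-catalysed carbonylative Sonogashira annulation of o-iodophenols with terminal arylacetylenes in a secondary amine, which delivers flavones. No stereocentre is created. The step needs carbonylative over direct coupling, which CO pressure and the crowded, electron-rich aryl–palladium (two ortho oxygen substituents slow direct alkyne transfer while CO still inserts) should secure, and flavone over aurone closure, which the secondary amine secures; only the hydroxyl next to the methoxy group is free, so only the 8-methoxy isomer can form.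

Step 11
Reactants: 19 5,7-bis(benzyloxy)-2-[3,5-bis(benzyloxy)-4-methoxyphenyl]-8-methoxychromen-4-one
Product: 21 5,7-bis(benzyloxy)-2-[3,5-bis(benzyloxy)-4-methoxyphenyl]-3-hydroxy-8-methoxychromen-4-one, via flavone epoxide 20 (not isolated)
Conditions: DMDO, acetone–CH2Cl2, 0 °C → rt; then p-TsOH·H2O (cat.), CH2Cl2, rt
Reagents that add atoms: dimethyldioxirane, CC1(C)OO1
Why: Dimethyldioxirane epoxidises the C2–C3 enol-ether double bond of the 5-O-protected flavone, and catalytic acid opens the epoxide at C2 to an oxocarbenium ion that loses H3 and tautomerises to the aromatic 3-hydroxychromone, a known flavone-to-flavonol oxidation sequence.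

Step 12
Reactants: 21 5,7-bis(benzyloxy)-2-[3,5-bis(benzyloxy)-4-methoxyphenyl]-3-hydroxy-8-methoxychromen-4-one
Product: 22 3,5,7-trihydroxy-2-(3,5-dihydroxy-4-methoxyphenyl)-8-methoxychromen-4-one
Conditions: H2 (1 atm), 10% Pd/C, THF–MeOH, rt
Reagents that add atoms: none
Why: Catalytic hydrogenolysis should cleave all four aryl benzyl ethers under neutral conditions that retain the methyl ethers and the flavonol C2–C3 double bond and, being acid-free, cannot trigger Wessely–Moser isomerisation of the 5-hydroxy-8-methoxy pattern.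

**Compound list**

1 | 2,4,6-trihydroxybenzaldehyde | O=Cc1c(O)cc(O)cc1O | starting material
2 | benzyl bromide | BrCc1ccccc1 | starting material
3 | 2,4-bis(benzyloxy)-6-hydroxybenzaldehyde | O=Cc1c(O)cc(OCc2ccccc2)cc1OCc1ccccc1 | intermediate
4 | 2,4-bis(benzyloxy)-6-(methoxymethoxy)benzaldehyde | O=Cc1c(OCOC)cc(OCc2ccccc2)cc1OCc1ccccc1 | intermediate
5 | 2,4-bis(benzyloxy)-6-(methoxymethoxy)phenyl formate | O=COc1c(OCOC)cc(OCc2ccccc2)cc1OCc1ccccc1 | intermediate (not isolated)
6 | 2,4-bis(benzyloxy)-6-(methoxymethoxy)phenol | Oc1c(OCOC)cc(OCc2ccccc2)cc1OCc1ccccc1 | intermediate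
7 | 1,5-bis(benzyloxy)-2-methoxy-3-(methoxymethoxy)benzene | COc1c(OCOC)cc(OCc2ccccc2)cc1OCc1ccccc1 | intermediate
8 | [4,6-bis(benzyloxy)-3-methoxy-2-(methoxymethoxy)phenyl]lithium | COc1c(OCOC)c([Li])c(OCc2ccccc2)cc1OCc1ccccc1 | intermediate (not isolated)
9 | 1,5-bis(benzyloxy)-2-iodo-4-methoxy-3-(methoxymethoxy)benzene | COc1c(OCOC)c(I)c(OCc2ccccc2)cc1OCc1ccccc1 | intermediate
10 | 3,5-bis(benzyloxy)-2-iodo-6-methoxyphenol | COc1c(O)c(I)c(OCc2ccccc2)cc1OCc1ccccc1 | intermediate (key-step precursor)
11 | methyl 3,5-dihydroxy-4-methoxybenzoate | COC(=O)c1cc(O)c(OC)c(O)c1 | starting material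
12 | methyl 3,5-bis(benzyloxy)-4-methoxybenzoate | COC(=O)c1cc(OCc2ccccc2)c(OC)c(OCc2ccccc2)c1 | intermediate
13 | [3,5-bis(benzyloxy)-4-methoxyphenyl]methanol | OCc1cc(OCc2ccccc2)c(OC)c(OCc2ccccc2)c1 | intermediate
14 | 3,5-bis(benzyloxy)-4-methoxybenzaldehyde | O=Cc1cc(OCc2ccccc2)c(OC)c(OCc2ccccc2)c1 | intermediate (not isolated)
15 | 1,3-bis(benzyloxy)-5-ethynyl-2-methoxybenzene | C#Cc1cc(OCc2ccccc2)c(OC)c(OCc2ccccc2)c1 | intermediate (key-step precursor)
16 | carbon monoxide | [C-]#[O+] | starting material
17 | 1-[4,6-bis(benzyloxy)-2-hydroxy-3-methoxyphenyl]-3-[3,5-bis(benzyloxy)-4-methoxyphenyl]prop-2-yn-1-one | COc1c(O)c(C(=O)C#Cc2cc(OCc3ccccc3)c(OC)c(OCc3ccccc3)c2)c(OCc2ccccc2)cc1OCc1ccccc1 | intermediate (not isolated)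
18 | (E)-1-[4,6-bis(benzyloxy)-2-hydroxy-3-methoxyphenyl]-3-[3,5-bis(benzyloxy)-4-methoxyphenyl]-3-(diethylamino)prop-2-en-1-one | COc1c(O)c(C(=O)/C=C(/N(CC)CC)c2cc(OCc3ccccc3)c(OC)c(OCc3ccccc3)c2)c(OCc2ccccc2)cc1OCc1ccccc1 | intermediate (not isolated)
19 | 5,7-bis(benzyloxy)-2-[3,5-bis(benzyloxy)-4-methoxyphenyl]-8-methoxychromen-4-one | COc1c(OCc2ccccc2)cc(-c2cc(=O)c3c(OCc4ccccc4)cc(OCc4ccccc4)c(OC)c3o2)cc1OCc1ccccc1 | intermediate (key-step product)
20 | 5,7-bis(benzyloxy)-2-[3,5-bis(benzyloxy)-4-methoxyphenyl]-2,3-epoxy-8-methoxychroman-4-one (racemic; epoxide necessarily cis-fused; one enantiomer drawn) | COc1c(OCc2ccccc2)cc(OCc2ccccc2)c2c1O[C@]1(c3cc(OCc4ccccc4)c(OC)c(OCc4ccccc4)c3)O[C@@H]1C2=O | intermediate (not isolated)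
21 | 5,7-bis(benzyloxy)-2-[3,5-bis(benzyloxy)-4-methoxyphenyl]-3-hydroxy-8-methoxychromen-4-one | COc1c(OCc2ccccc2)cc(-c2oc3c(OC)c(OCc4ccccc4)cc(OCc4ccccc4)c3c(=O)c2O)cc1OCc1ccccc1 | intermediate
22 | 3,5,7-trihydroxy-2-(3,5-dihydroxy-4-methoxyphenyl)-8-methoxychromen-4-one (achiral) | COc1c(O)cc(-c2oc3c(OC)c(O)cc(O)c3c(=O)c2O)cc1O | target

**Step count.** Total: 12 steps. Longest linear sequence: 9 steps (steps 1–6, 10, 11, 12); the alkyne branch (steps 7–9) joins at step 10.

**Steps most likely to fail, with fallbacks**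

Step 10. Oxidative addition and CO uptake at the doubly ortho-substituted, electron-rich iodide may be slow, so that direct (non-carbonylative) alkynylation with benzofuran formation, aminocarbonylation by diethylamine, or 5-exo closure to the aurone compete. The fallback builds the same ynone without palladium; it sets out from 7 and 15 and comes back at 19 through 17. Aryllithium 8, generated from 7 as in step 5, is quenched with DMF instead of iodine to give 4,6-bis(benzyloxy)-3-methoxy-2-(methoxymethoxy)benzaldehyde F1. Alkyne 15 is deprotonated with n-BuLi (THF, −78 °C) to {[3,5-bis(benzyloxy)-4-methoxyphenyl]ethynyl}lithium F2, which adds to F1 to give racemic 1-[4,6-bis(benzyloxy)-3-methoxy-2-(methoxymethoxy)phenyl]-3-[3,5-bis(benzyloxy)-4-methoxyphenyl]prop-2-yn-1-ol F3. MnO2 oxidation should give the MOM-protected ynone 1-[4,6-bis(benzyloxy)-3-methoxy-2-(methoxymethoxy)phenyl]-3-[3,5-bis(benzyloxy)-4-methoxyphenyl]prop-2-yn-1-one F4. Dilute HCl in MeOH–THF removes the MOM group to give ynone 17, and diethylamine in ethanol closes ring C through enaminone 18 to flavone 19.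

Step 5. Lithiation may occur between the two benzyloxy groups, or at a benzylic CH2 followed by Wittig rearrangement, eroding regiocontrol and mass balance. The fallback replaces metalation by electrophilic substitution; it sets out from 7 and comes back at 10. The MOM group of 7 is removed first (HCl, MeOH–THF) to give 3,5-bis(benzyloxy)-2-methoxyphenol F5. F5 is then iodinated with N-iodosuccinimide in CH2Cl2 at low temperature. The position next to the hydroxyl is the less hindered of the two activated sites (the other lies between two benzyloxy groups), so 10 should predominate, with any para isomer removed by chromatography.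

Step 11. The dioxirane may over-oxidise the substrate (benzylic C–H of the benzyl ethers, the electron-rich rings), or the epoxide may open with ring contraction instead of enolisation. The fallback avoids an electrophilic oxidant on the intact flavone; it sets out from 19 and comes back at 21. Deprotonation at C3 with LDA (THF, −78 °C) gives {5,7-bis(benzyloxy)-2-[3,5-bis(benzyloxy)-4-methoxyphenyl]-8-methoxy-4-oxochromen-3-yl}lithium F6. Trapping with trimethyl borate gives dimethyl {5,7-bis(benzyloxy)-2-[3,5-bis(benzyloxy)-4-methoxyphenyl]-8-methoxy-4-oxochromen-3-yl}boronate F7. Oxidation in the same flask with H2O2/AcOH should give flavonol 21.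

**Further compounds**

F1 | step 10 | 4,6-bis(benzyloxy)-3-methoxy-2-(methoxymethoxy)benzaldehyde | COc1c(OCOC)c(C=O)c(OCc2ccccc2)cc1OCc1ccccc1
F2 | step 10 | {[3,5-bis(benzyloxy)-4-methoxyphenyl]ethynyl}lithium | [Li]C#Cc1cc(OCc2ccccc2)c(OC)c(OCc2ccccc2)c1
F3 | step 10 | 1-[4,6-bis(benzyloxy)-3-methoxy-2-(methoxymethoxy)phenyl]-3-[3,5-bis(benzyloxy)-4-methoxyphenyl]prop-2-yn-1-ol (racemic) | COc1c(OCOC)c(C(O)C#Cc2cc(OCc3ccccc3)c(OC)c(OCc3ccccc3)c2)c(OCc2ccccc2)cc1OCc1ccccc1
F4 | step 10 | 1-[4,6-bis(benzyloxy)-3-methoxy-2-(methoxymethoxy)phenyl]-3-[3,5-bis(benzyloxy)-4-methoxyphenyl]prop-2-yn-1-one | COc1c(OCOC)c(C(=O)C#Cc2cc(OCc3ccccc3)c(OC)c(OCc3ccccc3)c2)c(OCc2ccccc2)cc1OCc1ccccc1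
F5 | step 5 | 3,5-bis(benzyloxy)-2-methoxyphenol | COc1c(O)cc(OCc2ccccc2)cc1OCc1ccccc1
F6 | step 11 | {5,7-bis(benzyloxy)-2-[3,5-bis(benzyloxy)-4-methoxyphenyl]-8-methoxy-4-oxochromen-3-yl}lithium | COc1c(OCc2ccccc2)cc(-c2oc3c(OC)c(OCc4ccccc4)cc(OCc4ccccc4)c3c(=O)c2[Li])cc1OCc1ccccc1
F7 | step 11 | dimethyl {5,7-bis(benzyloxy)-2-[3,5-bis(benzyloxy)-4-methoxyphenyl]-8-methoxy-4-oxochromen-3-yl}boronate | COc1c(OCc2ccccc2)cc(-c2oc3c(OC)c(OCc4ccccc4)cc(OCc4ccccc4)c3c(=O)c2B(OC)OC)cc1OCc1ccccc1
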